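## Analysis of the target

The target is a daucane-type sesquiterpenoid ester: a bicyclo[5.3.0]decane in which a cyclopentane (C1–C5) shares the C1–C5 bond with a cycloheptane (C1, C5, C6, C7, C8, C9, C10). This numbering is kept for every intermediate: C1 is quaternary and carries a methyl group, C4 is the carbinol with the isopropyl group, C6 carries the 3-methylbutanoate, C8 carries the exocyclic methylidene carbon C14, and C9 and C10 are carbinols. There are six stereocentres, 1S, 4R, 5S, 6S, 9R and 10S. Taking the face of the C1 methyl as β, the C4 hydroxyl is β while H5, the C6 acyloxy group and both hydroxyls at C9 and C10 are α; the ring fusion is therefore trans, the C4 hydroxyl is cis to the C6 branch on the cyclopentane, and the 9,10-diol is cis and lies opposite the angular methyl. The sensitive groups are the ester (strong base, nucleophiles, unselective hydride), the tertiary C4 alcohol (elimination under acid), the allylic cis-diol, and the 1,1-disubstituted alkene at C8, which can slip into the ring or into conjugation with a C10 carbonyl. The hard points are the quaternary C1 at the ring fusion, the contiguous C4–C5–C6 triad, the closure of a seven-membered ring, and C10, which must receive its hydrogen on the methyl-bearing β face although reagents prefer the α face. The strategy rests on the segment C14=C8–C9–C10(O)–C1 of the seven-membered ring: C8 is bonded to C9, C9 is α to oxygenated C10, and C10 is flanked on its other side by quaternary C1, so it can form an enol derivative only toward C9. Read backwards, C8–C9 is the bond made when a C10 enol ether adds to the internal carbon of a terminal alkyne C8≡C14, and cutting it leaves a cyclopentane that already carries C1, C4, C5 and C6.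

## Retrosynthetic reasoning

**C9–O and C10–H.** The last operations only adjust the C9/C10 oxidation pattern. Target 30 is the desilylation product of 29; the C10–H bond of 29 is cut back to ketone 28, and the C9–O bond of 28 is cut, through alcohol 27 and dienolate 26, back to ketone 25. These cuts are chosen because C10 already carries its oxygen in 25 and can enolise in one direction only. The forward steps must deliver oxygen to C9 on the α face without moving the alkene, and hydride to C10 on the β face.

**C8–C9 (ring closure).** Ketone 25 is cut between C8 and C9 to the acetylenic silyl enol ether 24. Any other ring bond (C1–C10, C5–C6, C6–C7, C7–C8) would force a quaternary centre or a stereocentre to be made during a medium-ring closure. The C8–C9 cut creates no stereocentre, gives the C8 methylidene and the C10 carbonyl in the positions the target needs, and leaves every stereocentre on a five-membered ring where it can be set beforehand. The forward reaction has to close seven atoms in the exo mode and keep the alkene out of conjugation.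

**Enol ether and C9–C10.** 24 is the enol silane of methyl ketone 23. The C9–C10 bond of 23 is cut, through alcohol 22, to aldehyde 20 and methylmagnesium bromide 21: the aldehyde on quaternary C1 cannot enolise and takes the methyl nucleophile ahead of the hindered ester. 20 goes back through 19 and 18 to 17 by oxidation-level and protecting-group changes only; C10 is carried as a silyl-protected hydroxymethyl group because that group is inert to all the organometallic steps before it.

**C6–O (ester).** 17 is cut at the ester C–O bond to diol 15 and acid chloride 16. The cut is placed after the last carbanion addition to a ring carbonyl and before the enolate chemistry at C9, and it relies on the secondary C6 hydroxyl reacting ahead of the tertiary C4 hydroxyl.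

**C4–isopropyl.** 15 (through its silylalkyne 14) is cut at the C4–isopropyl bond to ketone 12 and isopropylmagnesium chloride 13. With C5 already substituted, the nucleophile has to come from the face opposite the C5 chain, which is the face the target requires.

**C5–C6.** 12 is an aldol: cutting C5–C6 gives the C4 enolate (10, 11), stored as enol silane 7, and aldehyde 9, made from alcohol 8. This one bond brings in C6, C7, C8 and C14 and sets C5 and C6. The forward step needs the anti aldol and approach of the aldehyde to the face of C5 away from the larger C1 substituent.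

**C1–CH3.** 7 is cut at the C1–methyl bond, through aluminium enolate 6, to enone 4 and trimethylaluminium 5. A catalytic asymmetric conjugate addition sets the only stereocentre that no other can control, and it produces the enolate exactly where the next bond is needed.

**C1–C10.** Enone 4 is the silyl ether of 3, which is cut at the ring–CH2OH bond to bromoenone 1 and stannane 2.

## Alternatives that were turned down

**Alternative 1:** The C1–CH3 and C5–C6 bonds are cut in one stroke and the synthesis is built around a three-component union: a chiral NHC–copper catalyst transfers methyl from aluminium to C1 of the cyclopentenone and the enolate is caught by the ynal to give the trans-disubstituted cyclopentanone aldol A1. In its favour: two skeletal bonds and three stereocentres (C1, C5, C6) arise in one flask from achiral pieces under catalytic control, and on stereocentres made per step it is clearly stronger than the gold closure, which makes none. Against it for this target: it closes no ring, so the seven-membered ring and the C8–C10 functionality remain unsolved. As a single operation it also asks a sluggish aluminium enolate next to a quaternary centre to add to a base-sensitive aldehyde in the presence of excess methylaluminium. The two plans are complementary: A1 is the same compound as 12, and the chosen route uses this union in two separate operations (steps 3 and 5) as its opening. What the chosen strategy adds is the ring closure, which delivers the methylidene and the C10 carbonyl in place.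

**Alternative 2:** The C1–C5 and C6–C7 bonds are cut, leading back to an alkyne tethered through C2–C3–C4 to a 1-siloxy-1-vinylcyclopropane. Forward, [Rh(CO)2Cl]2 joins the alkyne to the alkene, opens the cyclopropane and gives the bicyclo[5.3.0]decadiene A2 with a C9 silyl enol ether and a C5=C6 alkene. In its favour: both rings and two C–C bonds form in one atom-economical step, and the C5=C6 alkene allows H5 and the C6 oxygen to be added together from the α face. On one point it is stronger than the chosen route: oxidation of the C9=C10 enol ether would put the C10 oxygen on from the open α face, whereas the chosen route must bring hydrogen to C10 on the hindered face. Against it: quaternary C1 has to form at a fully substituted alkene terminus, and its configuration is controlled only by the remote C4 centre across the tether. The precursor needs an enantioselective tertiary propargylic carbinol and a siloxyvinylcyclopropane. A2 also lacks C14, so the methylidene must be added later by α-methylenation of a C9 ketone through a reactive enone, followed by reduction at C9. The step economy gained in the cycloaddition is spent again afterwards; the chosen strategy has C14, the C10 oxygen and all four cyclopentane stereocentres in place when the ring closes.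

**Alternative 3:** The C7–C8 and C1–C10 bonds are cut. Forward, dirhodium tetrakis[(S)-N-(dodecylbenzenesulfonyl)prolinate], Rh2(S-DOSP)4, transfers a vinylcarbenoid from a vinyldiazoacetate to the vinyl group of a cyclopentenyl diene, and the cis-divinylcyclopropane rearranges (Cope) to the bicyclic diene ester A3. In its favour: it is convergent and the seven-membered ring and quaternary C1 are made together under catalyst control, the shortest way to the bare skeleton; on convergence and on placing the asymmetric step in the ring-forming event it is stronger than the chosen route. Against it: A3 has C10 as an unoxidised methylene beside the quaternary centre and C7 as a doubly allylic methylene that would oxidise first. C14 arrives as an ester on a C8=C9 alkene and must be reduced and transposed into the methylidene with oxygen placed at C9. C4 has to be set later by isopropyl addition with no neighbouring stereocentre to guide it. The chosen strategy is longer before the ring closure, but its ring-forming step leaves only the C9 oxygen and the C10 hydrogen to be added.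

Key step: step 14

Assumption: the NHC ligand in step 3 is used as the enantiomer that delivers methyl to the Re face of the β-carbon of 4.

## Route

Step 1
Reactants: 1 3-bromocyclopent-2-en-1-one; 2 (tributylstannyl)methanol
Product: 3 3-(hydroxymethyl)cyclopent-2-en-1-one
Conditions: Pd(PPh3)4 (5 mol%), 1,4-dioxane, 90 °C
Reagents that add atoms: none
Why: Migita–Kosugi–Stille coupling: zerovalent palladium inserts readily into the C–Br bond of the vinylogous acyl bromide, and the hydroxymethyl group is transferred from tin in preference to butyl.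

Step 2
Reactants: 3 3-(hydroxymethyl)cyclopent-2-en-1-one
Product: 4 3-{[(tert-butyldimethylsilyl)oxy]methyl}cyclopent-2-en-1-one
Conditions: t-BuMe2SiCl, imidazole, DMF, 23 °C
Reagents that add atoms: tert-butyldimethylsilyl chloride, CC(C)(C)[Si](C)(C)Cl
Why: Standard silylation of a primary alcohol; the silyl ether does not chelate, survives the organometallic steps ahead and is bulkier than methyl, which matters in step 5.

Step 3
Reactants: 4 3-{[(tert-butyldimethylsilyl)oxy]methyl}cyclopent-2-en-1-one; 5 trimethylaluminium
Product: 7 tert-butyl(dimethyl){[(1S)-1-methyl-3-[(triethylsilyl)oxy]cyclopent-2-en-1-yl]methoxy}silane, via dimethylaluminium enolate 6 (not isolated)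
Conditions: Me3Al (3 equiv), Cu(OTf)2 (5 mol%), [Ag(NHC)]2 (2.5 mol%; NHC = the enantiomer of trans-1-(2,6-diethylphenyl)-4,5-diphenyl-3-(2-sulfonatophenyl)imidazolin-2-ylidene that gives the (1S) product), THF, −78 °C; then Et3SiOTf (excess), −78 → 0 °C
Reagents that add atoms: triethylsilyl trifluoromethanesulfonate, CC[Si](CC)(CC)OS(=O)(=O)C(F)(F)F
Why: Copper-catalysed asymmetric conjugate addition of a trialkylaluminium to a β-substituted cyclopentenone under a chiral NHC ligand, a known route to all-carbon quaternary centres; the catalyst delivers methyl to the Re face of the β-carbon and sets C1 as S. O-Silylation of aluminium enolate 6 stores the enolate regiochemistry (double bond toward C5), which deprotonation of the ketone could not give.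

Step 4
Reactants: 8 4-(trimethylsilyl)but-3-yn-1-ol
Product: 9 4-(trimethylsilyl)but-3-ynal
Conditions: Dess–Martin periodinane, CH2Cl2, 0 → 23 °C; used crude at once
Reagents that add atoms: none
Why: Dess–Martin oxidation under base-free conditions; the β,γ-acetylenic aldehyde isomerises to the allene with base, so it is neither purified nor stored.

Step 5
Reactants: 7 tert-butyl(dimethyl){[(1S)-1-methyl-3-[(triethylsilyl)oxy]cyclopent-2-en-1-yl]methoxy}silane; 9 4-(trimethylsilyl)but-3-ynal
Product: 12 (2S,3S)-3-{[(tert-butyldimethylsilyl)oxy]methyl}-2-[(1S)-1-hydroxy-4-(trimethylsilyl)but-3-yn-1-yl]-3-methylcyclopentan-1-one, via lithium enolate 10 (not isolated), via chlorozinc enolate 11 (not isolated)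
Conditions: MeLi, THF, 0 → 23 °C; ZnCl2, −78 °C; then 9, −78 °C
Reagents that add atoms: methyllithium, [Li]C (lithium of 10); zinc chloride, Cl[Zn]Cl (chlorozinc of 11)
Why: Methyllithium cleaves the Si–O bond to the regiodefined lithium enolate, and zinc chloride makes it less basic toward the enolisable aldehyde. The aldol addition runs through a closed Zimmerman–Traxler chair: the ring-locked E-enolate gives the anti relationship between C5 and C6 (6S), and the aldehyde approaches C5 anti to the bulkier silyloxymethyl group on C1, which puts the new chain trans to it (5S).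

Step 6
Reactants: 12 (2S,3S)-3-{[(tert-butyldimethylsilyl)oxy]methyl}-2-[(1S)-1-hydroxy-4-(trimethylsilyl)but-3-yn-1-yl]-3-methylcyclopentan-1-one; 13 isopropylmagnesium chloride
Product: 15 (1R,2S,3S)-3-{[(tert-butyldimethylsilyl)oxy]methyl}-2-[(1S)-1-hydroxybut-3-yn-1-yl]-3-methyl-1-(propan-2-yl)cyclopentan-1-ol, via trimethylsilyl-alkyne diol 14 (not isolated)
Conditions: i-PrMgCl (4 equiv), CeCl3 (4 equiv), THF, −78 → 0 °C; then MeOH, K2CO3, 23 °C
Reagents that add atoms: none
Why: Cerium-mediated Grignard addition suppresses enolisation and retro-aldol of the hindered β-alkoxy ketone; the nucleophile adds to the cyclopentanone face opposite the C5 side chain, so the C4 hydroxyl ends cis to that chain (4R). Methanol with K2CO3 then cleaves the alkynyl C–Si bond and leaves the O-silyl ether.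

Step 7
Reactants: 15 (1R,2S,3S)-3-{[(tert-butyldimethylsilyl)oxy]methyl}-2-[(1S)-1-hydroxybut-3-yn-1-yl]-3-methyl-1-(propan-2-yl)cyclopentan-1-ol; 16 3-methylbutanoyl chloride (isovaleryl chloride)
Product: 17 (1S)-1-[(1S,2R,5S)-5-{[(tert-butyldimethylsilyl)oxy]methyl}-2-hydroxy-5-methyl-2-(propan-2-yl)cyclopentyl]but-3-yn-1-yl 3-methylbutanoate
Conditions: pyridine, DMAP (cat.), CH2Cl2, 0 → 23 °C
Reagents that add atoms: none
Why: Acylation with an acid chloride under nucleophilic catalysis is selective for the secondary C6 hydroxyl; the tertiary C4 hydroxyl beside the isopropyl group does not react.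

Step 8
Reactants: 17 (1S)-1-[(1S,2R,5S)-5-{[(tert-butyldimethylsilyl)oxy]methyl}-2-hydroxy-5-methyl-2-(propan-2-yl)cyclopentyl]but-3-yn-1-yl 3-methylbutanoate
Product: 18 (1S)-1-[(1S,2R,5S)-2-hydroxy-5-(hydroxymethyl)-5-methyl-2-(propan-2-yl)cyclopentyl]but-3-yn-1-yl 3-methylbutanoate
Conditions: HF·pyridine, pyridine, THF, 0 → 23 °C
Reagents that add atoms: none
Why: Buffered fluoride cleaves the primary silyl ether; ester, alkyne and tertiary alcohol are inert.

Step 9
Reactants: 18 (1S)-1-[(1S,2R,5S)-2-hydroxy-5-(hydroxymethyl)-5-methyl-2-(propan-2-yl)cyclopentyl]but-3-yn-1-yl 3-methylbutanoate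
Product: 19 (1S)-1-[(1S,2R,5S)-5-formyl-2-hydroxy-5-methyl-2-(propan-2-yl)cyclopentyl]but-3-yn-1-yl 3-methylbutanoate
Conditions: Dess–Martin periodinane, CH2Cl2, 0 → 23 °C
Reagents that add atoms: none
Why: Dess–Martin oxidation of the primary neopentyl alcohol; the aldehyde has no α-hydrogen and cannot form a lactol with the C4 hydroxyl, which sits on the other face of the ring.

Step 10
Reactants: 19 (1S)-1-[(1S,2R,5S)-5-formyl-2-hydroxy-5-methyl-2-(propan-2-yl)cyclopentyl]but-3-yn-1-yl 3-methylbutanoate
Product: 20 (1S)-1-[(1S,2R,5S)-5-formyl-5-methyl-2-(propan-2-yl)-2-[(triethylsilyl)oxy]cyclopentyl]but-3-yn-1-yl 3-methylbutanoate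
Conditions: Et3SiOTf, 2,6-lutidine, CH2Cl2, −78 → 0 °C
Reagents that add atoms: triethylsilyl trifluoromethanesulfonate, CC[Si](CC)(CC)OS(=O)(=O)C(F)(F)F
Why: A silyl triflate is needed for the hindered tertiary alcohol; the aldehyde cannot enolise, so no enol silane forms. The ether keeps the C4 oxygen away from the activated alkyne in step 14.

Step 11
Reactants: 20 (1S)-1-[(1S,2R,5S)-5-formyl-5-methyl-2-(propan-2-yl)-2-[(triethylsilyl)oxy]cyclopentyl]but-3-yn-1-yl 3-methylbutanoate; 21 methylmagnesium bromide
Product: 22 (1S)-1-[(1S,2R,5S)-5-(1-hydroxyethyl)-5-methyl-2-(propan-2-yl)-2-[(triethylsilyl)oxy]cyclopentyl]but-3-yn-1-yl 3-methylbutanoate (both carbinol epimers)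
Conditions: MeMgBr (2.2 equiv), THF, −78 °C
Reagents that add atoms: none
Why: Grignard addition to an aldehyde is much faster at −78 °C than attack on the hindered secondary ester; the excess covers partial deprotonation of the alkyne, and the new carbinol centre is removed in step 12.

Step 12
Reactants: 22 (1S)-1-[(1S,2R,5S)-5-(1-hydroxyethyl)-5-methyl-2-(propan-2-yl)-2-[(triethylsilyl)oxy]cyclopentyl]but-3-yn-1-yl 3-methylbutanoate
Product: 23 (1S)-1-[(1S,2R,5S)-5-acetyl-5-methyl-2-(propan-2-yl)-2-[(triethylsilyl)oxy]cyclopentyl]but-3-yn-1-yl 3-methylbutanoate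
Conditions: Dess–Martin periodinane, CH2Cl2, 0 → 23 °C
Reagents that add atoms: none
Why: Dess–Martin oxidation of the secondary alcohol gives the methyl ketone without touching alkyne, ester or silyl ether.

Step 13
Reactants: 23 (1S)-1-[(1S,2R,5S)-5-acetyl-5-methyl-2-(propan-2-yl)-2-[(triethylsilyl)oxy]cyclopentyl]but-3-yn-1-yl 3-methylbutanoate
Product: 24 (1S)-1-[(1S,2R,5S)-5-{1-[(tert-butyldimethylsilyl)oxy]ethenyl}-5-methyl-2-(propan-2-yl)-2-[(triethylsilyl)oxy]cyclopentyl]but-3-yn-1-yl 3-methylbutanoate
Conditions: t-BuMe2SiOTf, Et3N, CH2Cl2, −78 → 0 °C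
Reagents that add atoms: tert-butyldimethylsilyl trifluoromethanesulfonate, CC(C)(C)[Si](C)(C)OS(=O)(=O)C(F)(F)F
Why: Soft enolisation with a silyl triflate and an amine: C1 is quaternary, so only the methyl group can enolise, and the ester is not enolised under these conditions.

Step 14
Reactants: 24 (1S)-1-[(1S,2R,5S)-5-{1-[(tert-butyldimethylsilyl)oxy]ethenyl}-5-methyl-2-(propan-2-yl)-2-[(triethylsilyl)oxy]cyclopentyl]but-3-yn-1-yl 3-methylbutanoate
Product: 25 (1S,4R,5S,6S)-10-oxo-4-[(triethylsilyl)oxy]dauc-8(14)-en-6-yl 3-methylbutanoate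
Conditions: [{(Ar3SiC≡C)3P}Au]NTf2 (5 mol%; Ar = 3,5-(t-Bu)2-4-MeOC6H2), t-BuOH (1.2 equiv), 4 Å MS, CH2Cl2, 23 °C
Reagents that add atoms: none
Why: The cationic monovalent gold complex binds the terminal alkyne, and C9 of the silyl enol ether adds anti to gold at the internal carbon C8, where a gold-bound terminal alkyne carries most of its positive charge. The silyloxocarbenium ion that results hands its silyl group to tert-butanol and the vinylgold species is protonated, which releases ketone 25 with the exocyclic methylidene and returns the catalyst. The closest known reaction type is the gold-catalysed carbocyclisation of acetylenic silyl enol ethers (a Conia-ene-type cycloisomerisation), which reaches seven-membered methylidenecycloalkanones when a bulky, cavity-shaped phosphine is used. The one ring formed is the cycloheptane and it closes in the 7-exo-dig mode; the 8-endo-dig mode would need attack at the unsubstituted alkyne terminus and a larger ring. No stereocentre is created, so C1, C4, C5 and C6 are not at risk. The step needs exo over endo attack, which the terminal alkyne and the ligand pocket secure, and a single enol ether regioisomer, which the quaternary C1 guarantees. It also needs the new alkene to stay out of conjugation, so the medium is kept free of strong acid and the reaction is stopped at full conversion. The trans arrangement of the two chains on the cyclopentane lets C9 and C8 meet with no more strain than that of a trans-fused hydroazulene.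

Step 15
Reactants: 25 (1S,4R,5S,6S)-10-oxo-4-[(triethylsilyl)oxy]dauc-8(14)-en-6-yl 3-methylbutanoate
Product: 27 (1S,4R,5S,6S,9R)-9-hydroxy-10-oxo-4-[(triethylsilyl)oxy]dauc-8(14)-en-6-yl 3-methylbutanoate, via potassium dienolate 26 (not isolated)
Conditions: KN(SiMe3)2 (1.05 equiv), THF, −78 °C; then 2-(phenylsulfonyl)-3-phenyloxaziridine, −78 °C
Reagents that add atoms: potassium bis(trimethylsilyl)amide, C[Si](C)(C)[N-][Si](C)(C)C.[K+] (potassium of 26); 2-(phenylsulfonyl)-3-phenyloxaziridine, O=S(=O)(N1OC1c1ccccc1)c1ccccc1 (oxygen at C9)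
Why: Deprotonation at C9, which is both α to the ketone and allylic, gives the extended enolate 26; N-sulfonyloxaziridines transfer oxygen to the α-carbon of such enolates, so the exocyclic alkene stays in place (enolate hydroxylation). Oxygen arrives on the α face, away from the axial C1 methyl (9R).

Step 16
Reactants: 27 (1S,4R,5S,6S,9R)-9-hydroxy-10-oxo-4-[(triethylsilyl)oxy]dauc-8(14)-en-6-yl 3-methylbutanoate
Product: 28 (1S,4R,5S,6S,9R)-9-[(tert-butyldimethylsilyl)oxy]-10-oxo-4-[(triethylsilyl)oxy]dauc-8(14)-en-6-yl 3-methylbutanoate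
Conditions: t-BuMe2SiOTf, 2,6-lutidine, CH2Cl2, −78 → 0 °C
Reagents that add atoms: tert-butyldimethylsilyl trifluoromethanesulfonate, CC(C)(C)[Si](C)(C)OS(=O)(=O)C(F)(F)F
Why: Silylation removes the free hydroxyl, which would otherwise bind the hydride reagent and steer it to the α face, and puts a large group on that face.

Step 17
Reactants: 28 (1S,4R,5S,6S,9R)-9-[(tert-butyldimethylsilyl)oxy]-10-oxo-4-[(triethylsilyl)oxy]dauc-8(14)-en-6-yl 3-methylbutanoate
Product: 29 (1S,4R,5S,6S,9R,10S)-9-[(tert-butyldimethylsilyl)oxy]-10-hydroxy-4-[(triethylsilyl)oxy]dauc-8(14)-en-6-yl 3-methylbutanoate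
Conditions: LiBH(s-Bu)3, THF, −78 °C
Reagents that add atoms: none
Why: Felkin–Anh-controlled hydride addition: with the C9–H bond held near the plane of the C8 methylidene by allylic strain, the C9–O bond stands across the carbonyl on the α face, so the bulky hydride adds anti to it from the β face and gives the 10S alcohol cis to the C9 oxygen. The ester is inert to this reagent at −78 °C.

Step 18
Reactants: 29 (1S,4R,5S,6S,9R,10S)-9-[(tert-butyldimethylsilyl)oxy]-10-hydroxy-4-[(triethylsilyl)oxy]dauc-8(14)-en-6-yl 3-methylbutanoate
Product: 30 (1S,4R,5S,6S,9R,10S)-4,9,10-trihydroxydauc-8(14)-en-6-yl 3-methylbutanoate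
Conditions: HF·pyridine, pyridine, THF, 0 → 23 °C
Reagents that add atoms: none
Why: Fluoride cleaves the secondary tert-butyldimethylsilyl ether and the tertiary triethylsilyl ether in one operation under buffered conditions that spare the ester and the allylic diol.

## Compound list

1 | 3-bromocyclopent-2-en-1-one | O=C1C=C(Br)CC1 | starting material
2 | (tributylstannyl)methanol | CCCC[Sn](CCCC)(CCCC)CO | starting material
3 | 3-(hydroxymethyl)cyclopent-2-en-1-one | O=C1C=C(CO)CC1 | intermediate
4 | 3-{[(tert-butyldimethylsilyl)oxy]methyl}cyclopent-2-en-1-one | O=C1C=C(CO[Si](C)(C)C(C)(C)C)CC1 | intermediate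
5 | trimethylaluminium | C[Al](C)C | starting material
6 | dimethylaluminium (3S)-3-{[(tert-butyldimethylsilyl)oxy]methyl}-3-methylcyclopent-1-en-1-olate | C[Al](C)OC1=C[C@](C)(CC1)CO[Si](C)(C)C(C)(C)C | intermediate
7 | tert-butyl(dimethyl){[(1S)-1-methyl-3-[(triethylsilyl)oxy]cyclopent-2-en-1-yl]methoxy}silane | CC[Si](CC)(CC)OC1=C[C@](C)(CC1)CO[Si](C)(C)C(C)(C)C | intermediate
8 | 4-(trimethylsilyl)but-3-yn-1-ol | C[Si](C)(C)C#CCCO | starting material
9 | 4-(trimethylsilyl)but-3-ynal | C[Si](C)(C)C#CCC=O | intermediate
10 | lithium (3S)-3-{[(tert-butyldimethylsilyl)oxy]methyl}-3-methylcyclopent-1-en-1-olate | [Li]OC1=C[C@](C)(CC1)CO[Si](C)(C)C(C)(C)C | intermediate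
11 | chlorozinc (3S)-3-{[(tert-butyldimethylsilyl)oxy]methyl}-3-methylcyclopent-1-en-1-olate | Cl[Zn]OC1=C[C@](C)(CC1)CO[Si](C)(C)C(C)(C)C | intermediate
12 | (2S,3S)-3-{[(tert-butyldimethylsilyl)oxy]methyl}-2-[(1S)-1-hydroxy-4-(trimethylsilyl)but-3-yn-1-yl]-3-methylcyclopentan-1-one | C[Si](C)(C)C#CC[C@H](O)[C@@H]1[C@](C)(CCC1=O)CO[Si](C)(C)C(C)(C)C | intermediate
13 | isopropylmagnesium chloride | CC(C)[Mg]Cl | starting material
14 | (1R,2S,3S)-3-{[(tert-butyldimethylsilyl)oxy]methyl}-2-[(1S)-1-hydroxy-4-(trimethylsilyl)but-3-yn-1-yl]-3-methyl-1-(propan-2-yl)cyclopentan-1-ol | C[Si](C)(C)C#CC[C@H](O)[C@@H]1[C@](C)(CC[C@@]1(O)C(C)C)CO[Si](C)(C)C(C)(C)C | intermediate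
15 | (1R,2S,3S)-3-{[(tert-butyldimethylsilyl)oxy]methyl}-2-[(1S)-1-hydroxybut-3-yn-1-yl]-3-methyl-1-(propan-2-yl)cyclopentan-1-ol | C#CC[C@H](O)[C@@H]1[C@](C)(CC[C@@]1(O)C(C)C)CO[Si](C)(C)C(C)(C)C | intermediate
16 | 3-methylbutanoyl chloride (isovaleryl chloride) | CC(C)CC(Cl)=O | starting material
17 | (1S)-1-[(1S,2R,5S)-5-{[(tert-butyldimethylsilyl)oxy]methyl}-2-hydroxy-5-methyl-2-(propan-2-yl)cyclopentyl]but-3-yn-1-yl 3-methylbutanoate | C#CC[C@H](OC(=O)CC(C)C)[C@@H]1[C@](C)(CC[C@@]1(O)C(C)C)CO[Si](C)(C)C(C)(C)C | intermediate
18 | (1S)-1-[(1S,2R,5S)-2-hydroxy-5-(hydroxymethyl)-5-methyl-2-(propan-2-yl)cyclopentyl]but-3-yn-1-yl 3-methylbutanoate | C#CC[C@H](OC(=O)CC(C)C)[C@@H]1[C@](C)(CC[C@@]1(O)C(C)C)CO | intermediate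
19 | (1S)-1-[(1S,2R,5S)-5-formyl-2-hydroxy-5-methyl-2-(propan-2-yl)cyclopentyl]but-3-yn-1-yl 3-methylbutanoate | C#CC[C@H](OC(=O)CC(C)C)[C@@H]1[C@](C)(CC[C@@]1(O)C(C)C)C=O | intermediate
20 | (1S)-1-[(1S,2R,5S)-5-formyl-5-methyl-2-(propan-2-yl)-2-[(triethylsilyl)oxy]cyclopentyl]but-3-yn-1-yl 3-methylbutanoate | C#CC[C@H](OC(=O)CC(C)C)[C@@H]1[C@](C)(CC[C@@]1(O[Si](CC)(CC)CC)C(C)C)C=O | intermediate
21 | methylmagnesium bromide | C[Mg]Br | starting material
22 | (1S)-1-[(1S,2R,5S)-5-(1-hydroxyethyl)-5-methyl-2-(propan-2-yl)-2-[(triethylsilyl)oxy]cyclopentyl]but-3-yn-1-yl 3-methylbutanoate, both carbinol epimers | C#CC[C@H](OC(=O)CC(C)C)[C@@H]1[C@](C)(CC[C@@]1(O[Si](CC)(CC)CC)C(C)C)C(C)O | intermediate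
23 | (1S)-1-[(1S,2R,5S)-5-acetyl-5-methyl-2-(propan-2-yl)-2-[(triethylsilyl)oxy]cyclopentyl]but-3-yn-1-yl 3-methylbutanoate | C#CC[C@H](OC(=O)CC(C)C)[C@@H]1[C@](C)(CC[C@@]1(O[Si](CC)(CC)CC)C(C)C)C(C)=O | intermediate
24 | (1S)-1-[(1S,2R,5S)-5-{1-[(tert-butyldimethylsilyl)oxy]ethenyl}-5-methyl-2-(propan-2-yl)-2-[(triethylsilyl)oxy]cyclopentyl]but-3-yn-1-yl 3-methylbutanoate | C#CC[C@H](OC(=O)CC(C)C)[C@@H]1[C@](C)(CC[C@@]1(O[Si](CC)(CC)CC)C(C)C)C(=C)O[Si](C)(C)C(C)(C)C | intermediate
25 | (1S,4R,5S,6S)-10-oxo-4-[(triethylsilyl)oxy]dauc-8(14)-en-6-yl 3-methylbutanoate | C=C1C[C@H](OC(=O)CC(C)C)[C@@H]2[C@](C)(CC[C@@]2(O[Si](CC)(CC)CC)C(C)C)C(=O)C1 | intermediate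
26 | potassium dienolate of 25 (C10–O–K, C9=C10, C8=C14) | C=C1C[C@H](OC(=O)CC(C)C)[C@@H]2[C@](C)(CC[C@@]2(O[Si](CC)(CC)CC)C(C)C)C([O-])=C1.[K+] | intermediate
27 | (1S,4R,5S,6S,9R)-9-hydroxy-10-oxo-4-[(triethylsilyl)oxy]dauc-8(14)-en-6-yl 3-methylbutanoate | C=C1C[C@H](OC(=O)CC(C)C)[C@@H]2[C@](C)(CC[C@@]2(O[Si](CC)(CC)CC)C(C)C)C(=O)[C@@H]1O | intermediate
28 | (1S,4R,5S,6S,9R)-9-[(tert-butyldimethylsilyl)oxy]-10-oxo-4-[(triethylsilyl)oxy]dauc-8(14)-en-6-yl 3-methylbutanoate | C=C1C[C@H](OC(=O)CC(C)C)[C@@H]2[C@](C)(CC[C@@]2(O[Si](CC)(CC)CC)C(C)C)C(=O)[C@@H]1O[Si](C)(C)C(C)(C)C | intermediate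
29 | (1S,4R,5S,6S,9R,10S)-9-[(tert-butyldimethylsilyl)oxy]-10-hydroxy-4-[(triethylsilyl)oxy]dauc-8(14)-en-6-yl 3-methylbutanoate | C=C1C[C@H](OC(=O)CC(C)C)[C@@H]2[C@](C)(CC[C@@]2(O[Si](CC)(CC)CC)C(C)C)[C@H](O)[C@@H]1O[Si](C)(C)C(C)(C)C | intermediate
30 | (1S,4R,5S,6S,9R,10S)-4,9,10-trihydroxydauc-8(14)-en-6-yl 3-methylbutanoate | C=C1C[C@H](OC(=O)CC(C)C)[C@@H]2[C@](C)(CC[C@@]2(O)C(C)C)[C@H](O)[C@@H]1O | target

## Step count and least certain steps

Total step count: 18. Longest linear sequence: 17 steps (steps 1–3 and 5–18, from 1); step 4 prepares aldehyde 9 on a side branch.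

**Step 14 (key step).** The seven-membered closure may be slow enough for other paths of the gold-bound alkyne to take over: protodesilylation of the enol silane back to 23, attack of the neighbouring ester carbonyl oxygen on the activated alkyne followed by alkyne hydration, or acid-induced migration of the new alkene into conjugation. Fallback: the same C8–C9 bond is formed by palladium-catalysed intramolecular α-alkenylation of the ketone. It sets out from 23: bromoboration of the terminal alkyne with B-bromo-9-borabicyclo[3.3.1]nonane and protonolysis with acetic acid give the 2-bromoalkene (1S)-1-[(1S,2R,5S)-5-acetyl-5-methyl-2-(propan-2-yl)-2-[(triethylsilyl)oxy]cyclopentyl]-3-bromobut-3-en-1-yl 3-methylbutanoate F1, and Pd(PPh3)4 with potassium phenoxide in THF at reflux couples the methyl ketone enolate with the vinyl bromide to give 25, where the route is rejoined.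

**Step 17.** Hydride may be delivered to the α face instead, because the axial C1 methyl sits on the β face next to the carbonyl; this would give the 10-epimer (trans-diol), and it is the weakest stereochemical point of the endgame. Fallback: both C–O bonds are made at once by syn-dihydroxylation on the open α face, which is the classical way to a cis-diol lying opposite an angular methyl. It sets out from 25: KN(SiMe3)2 and N-phenylbis(trifluoromethanesulfonimide) give the enol triflate (1S,4R,5S,6S)-4-[(triethylsilyl)oxy]-10-{[(trifluoromethyl)sulfonyl]oxy}dauca-8(14),9-dien-6-yl 3-methylbutanoate F2. Reduction with Pd(OAc)2, PPh3, HCO2H and Bu3N gives the diene (1R,4R,5S,6S)-4-[(triethylsilyl)oxy]dauca-8(14),9-dien-6-yl 3-methylbutanoate F3. One equivalent of OsO4 in pyridine/THF at low temperature, with reductive work-up, gives the 9α,10α-diol (1S,4R,5S,6S,9R,10S)-9,10-dihydroxy-4-[(triethylsilyl)oxy]dauc-8(14)-en-6-yl 3-methylbutanoate F4, and the conditions of step 18 take F4 to 30. The limit of this fallback is competition from the exocyclic alkene, which is why the oxidant is kept to one equivalent.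

**Step 15.** The oxidant may attack at the γ-carbon C14 or on the β face, proton transfer may move the alkene into conjugation, or the C6 ester may transfer its acyl group to the enolate. Fallback: Rubottom oxidation in place of enolate oxidation. It sets out from 25: t-BuMe2SiOTf and Et3N give the silyl dienol ether (1S,4R,5S,6S)-10-[(tert-butyldimethylsilyl)oxy]-4-[(triethylsilyl)oxy]dauca-8(14),9-dien-6-yl 3-methylbutanoate F5. Its electron-rich C9=C10 bond is epoxidised by dimethyldioxirane at −78 °C from the α face, and silyl migration gives 28 directly, where the route is rejoined.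

**Step 5.** The C6 configuration may come out with poor simple diastereoselection because the chair is loose for a zinc or lithium enolate, the facial preference at C5 may be eroded, and the enolate may isomerise aldehyde 9 to the allenyl aldehyde. Fallback for C6: both epimers are used and the wrong one is corrected by inversion instead of aldol control. It sets out from 7 and 9: the epimeric aldol (2S,3S)-3-{[(tert-butyldimethylsilyl)oxy]methyl}-2-[(1R)-1-hydroxy-4-(trimethylsilyl)but-3-yn-1-yl]-3-methylcyclopentan-1-one F6 is taken through the conditions of step 6 to the epimeric diol (1R,2S,3S)-3-{[(tert-butyldimethylsilyl)oxy]methyl}-2-[(1R)-1-hydroxybut-3-yn-1-yl]-3-methyl-1-(propan-2-yl)cyclopentan-1-ol F7. Mitsunobu esterification of F7 with 3-methylbutanoic acid, PPh3 and diisopropyl azodicarboxylate inverts C6 and gives 17, where the route is rejoined.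

## Further compounds

F1 | step 14 | (1S)-1-[(1S,2R,5S)-5-acetyl-5-methyl-2-(propan-2-yl)-2-[(triethylsilyl)oxy]cyclopentyl]-3-bromobut-3-en-1-yl 3-methylbutanoate | C=C(Br)C[C@H](OC(=O)CC(C)C)[C@@H]1[C@](C)(CC[C@@]1(O[Si](CC)(CC)CC)C(C)C)C(C)=O
F2 | step 17 | (1S,4R,5S,6S)-4-[(triethylsilyl)oxy]-10-{[(trifluoromethyl)sulfonyl]oxy}dauca-8(14),9-dien-6-yl 3-methylbutanoate | C=C1C[C@H](OC(=O)CC(C)C)[C@@H]2[C@](C)(CC[C@@]2(O[Si](CC)(CC)CC)C(C)C)C(OS(=O)(=O)C(F)(F)F)=C1
F3 | step 17 | (1R,4R,5S,6S)-4-[(triethylsilyl)oxy]dauca-8(14),9-dien-6-yl 3-methylbutanoate | C=C1C[C@H](OC(=O)CC(C)C)[C@@H]2[C@](C)(CC[C@@]2(O[Si](CC)(CC)CC)C(C)C)C=C1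
F4 | step 17 | (1S,4R,5S,6S,9R,10S)-9,10-dihydroxy-4-[(triethylsilyl)oxy]dauc-8(14)-en-6-yl 3-methylbutanoate | C=C1C[C@H](OC(=O)CC(C)C)[C@@H]2[C@](C)(CC[C@@]2(O[Si](CC)(CC)CC)C(C)C)[C@H](O)[C@@H]1O
F5 | step 15 | (1S,4R,5S,6S)-10-[(tert-butyldimethylsilyl)oxy]-4-[(triethylsilyl)oxy]dauca-8(14),9-dien-6-yl 3-methylbutanoate | C=C1C[C@H](OC(=O)CC(C)C)[C@@H]2[C@](C)(CC[C@@]2(O[Si](CC)(CC)CC)C(C)C)C(O[Si](C)(C)C(C)(C)C)=C1
F6 | step 5 | (2S,3S)-3-{[(tert-butyldimethylsilyl)oxy]methyl}-2-[(1R)-1-hydroxy-4-(trimethylsilyl)but-3-yn-1-yl]-3-methylcyclopentan-1-one | C[Si](C)(C)C#CC[C@@H](O)[C@@H]1[C@](C)(CCC1=O)CO[Si](C)(C)C(C)(C)C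
F7 | step 5 | (1R,2S,3S)-3-{[(tert-butyldimethylsilyl)oxy]methyl}-2-[(1R)-1-hydroxybut-3-yn-1-yl]-3-methyl-1-(propan-2-yl)cyclopentan-1-ol | C#CC[C@@H](O)[C@@H]1[C@](C)(CC[C@@]1(O)C(C)C)CO[Si](C)(C)C(C)(C)C
A1 | alternative 1 | (2S,3S)-3-{[(tert-butyldimethylsilyl)oxy]methyl}-2-[(1S)-1-hydroxy-4-(trimethylsilyl)but-3-yn-1-yl]-3-methylcyclopentan-1-one | C[Si](C)(C)C#CC[C@H](O)[C@@H]2[C@](C)(CCC2=O)CO[Si](C)(C)C(C)(C)C
A2 | alternative 2 | (1R,4R)-9-[(tert-butyldimethylsilyl)oxy]-4-[(triethylsilyl)oxy]-14-nordauca-5,9-diene | C1CC=C2[C@](C)(CC[C@@]2(O[Si](CC)(CC)CC)C(C)C)C=C1O[Si](C)(C)C(C)(C)C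
A3 | alternative 3 | methyl bicyclo[5.3.0]deca-5,8-diene-8-carboxylate with the C1 methyl (1R) and a C4 ethylene ketal (daucane positions) | COC(=O)C1=CC[C@@]2(C)CCC3(OCCO3)C2=CC1
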